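**Strategy**

The γ-lactone C19(=O)–O–C10 is read as the Baeyer–Villiger product of a cyclobutanone C10–C19(=O)–C4–C5 fused to ring B. This four-membered ring is made by an intramolecular keteniminium–alkene (2+2) cycloaddition: a keteniminium at C10 (on C9) and a vinyl group C5=C4 (on C6) unite to form C19–C4 and C5–C10 at once, closing ring B (C5, C6, C8, C9, C10) and setting C5 and C10. The precursor is a C/D bicyclo[3.2.1]octane carrying a pyrrolidine amide arm at C9 and an α-vinyl ester arm at C8. Ring A then closes by aldol formation of C3–C4.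

Key step: step 12

Remark on the chemistry: gibberellane numbering and the customary α/β descriptors of gibberellin drawings are used (9β-H; 15β is the endo face of the two-carbon bridge, anti to C14). C10 (compounds 5–19), C6 (18–26), C4 (24–26), C3 (27) and sulfur (18) are epimer mixtures that converge later (steps 12, 17, 17, 18 and 11) and are left unassigned in the SMILES. "C10 arm" means the 4-(tert-butyldimethylsilyloxy)-1-(pyrrolidine-1-carbonyl)butyl group.

**Route**

Step 1
Reactants: 1 pent-4-enoyl chloride; 2 pyrrolidine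
Product: 3 1-(pyrrolidin-1-yl)pent-4-en-1-one
Conditions: Et3N, CH2Cl2, 0 °C → rt
Reagents that add atoms: none
Why: N-acylation of a secondary amine by an acid chloride (Schotten–Baumann type) should give the tertiary amide that holds C19 and C10 and later serves as the keteniminium precursor.

Step 2
Reactants: 3 1-(pyrrolidin-1-yl)pent-4-en-1-one; 4 (3-bromopropoxy)(tert-butyl)dimethylsilane
Product: 5 racemic 2-[3-(tert-butyldimethylsilyloxy)propyl]-1-(pyrrolidin-1-yl)pent-4-en-1-one
Conditions: LiN(i-Pr)2, THF, −78 °C; then 4, DMPU, −78 → 0 °C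
Reagents that add atoms: none
Why: Amide enolate alkylation (SN2 at a primary bromide) attaches C1–C3 to C10, and the new center may stay racemic because C10 becomes sp2 in step 12.

Step 3
Reactants: 5 racemic alkylated amide
Product: 6 racemic 6-(tert-butyldimethylsilyloxy)-3-(pyrrolidine-1-carbonyl)hexanal
Conditions: O3, CH2Cl2, −78 °C; then PPh3, −78 °C → rt
Reagents that add atoms: ozone, [O-][O+]=O
Why: Ozonolysis with reductive work-up cleaves the only alkene and unveils the aldehyde carbon C8 next to the enolizable CH2 (C9).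

Step 4
Reactants: 6 aldehyde; 7 but-3-en-2-one
Product: 9 (4R)-4-[4-(tert-butyldimethylsilyloxy)-1-(pyrrolidine-1-carbonyl)butyl]cyclohex-2-en-1-one, via keto aldehyde 8 (not isolated)
Conditions: (S)-α,α-diphenylprolinol trimethylsilyl ether (10 mol %), ethyl 3,4-dihydroxybenzoate (20 mol %), neat, 4 °C; then LiOH, i-PrOH, rt
Reagents that add atoms: none
Why: Enamine-catalysed Michael addition followed by intramolecular aldol condensation (Robinson annulation, 6-(enolexo)-exo-trig closure of ring C): the anti E-enamine of 6 is shielded on one face by the CPh2(OSiMe3) group of the (S)-catalyst, so the enone adds to the open face and sets C9 (2S in 8, 4R in 9).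

Step 5
Reactants: 9 cyclohexenone; 10 1-(tert-butyldimethylsilyloxy)-1-methoxyethene
Product: 11 silyl enol ether of the 1,4-adduct (CH2CO2Me on C8 trans to the C10 arm)
Conditions: TBSOTf (10 mol %), CH2Cl2, −78 °C
Reagents that add atoms: none
Why: Mukaiyama–Michael addition with silyl transfer places C6 and C7 on C8 anti to the C9 side chain and stores the enolate as the silyl enol ether needed for step 6 (this C8 center is erased there).

Step 6
Reactants: 11 silyl enol ether
Product: 12 methyl 2-{(6S)-6-(C10 arm)-3-oxocyclohex-1-en-1-yl}acetate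
Conditions: Pd(OAc)2 (1.1 equiv), MeCN, rt
Reagents that add atoms: none
Why: Saegusa–Ito oxidation (palladation at C14 and β-hydride elimination of H8) should return the enone, now carrying the acetate arm on the β-carbon C8.

Step 7
Reactants: 12 enone; 13 (2-bromoallyl)trimethylsilane
Product: 14 methyl 2-{1-(2-bromoprop-2-en-1-yl)-2-(C10 arm)-5-oxocyclohexyl}acetate (bromoallyl trans to the C10 arm; C8 and C9 as in the target)
Conditions: TiCl4 (2.2 equiv), CH2Cl2, −78 °C
Reagents that add atoms: none
Why: Hosomi–Sakurai conjugate allylation creates the quaternary C8, since allylic 1,2-strain holds the C9 side chain pseudoaxial and the allylsilane attacks the opposite face, placing C15 trans and C6 cis to the C10 arm.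

Step 8
Reactants: 14 bromoallyl ketone
Product: 15 methyl 2-{5-hydroxy-6-methylidene-2-(C10 arm)bicyclo[3.2.1]octan-1-yl}acetate (C/D bicycle with free 13-OH)
Conditions: CrCl2 (6 equiv), NiCl2 (5 mol %), DMF, 50 °C
Reagents that add atoms: none
Why: Nozaki–Hiyama–Kishi reaction, in which zerovalent nickel activates the alkenyl bromide and the alkenyl–chromium species (trivalent chromium) adds to the C13 ketone in a 5-exo-trig closure of ring D; the C13 configuration is forced by the one-carbon reach of the axial C15 arm and the step gives the 13-hydroxy-16-methylene unit directly.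

Step 9
Reactants: 15 bicyclic tertiary alcohol
Product: 16 13-O-triethylsilyl ether of 15
Conditions: TESOTf, 2,6-lutidine, CH2Cl2, 0 °C
Reagents that add atoms: triethylsilyl trifluoromethanesulfonate, CC[Si](CC)(CC)OS(=O)(=O)C(F)(F)F
Why: Silylation with a silyl triflate protects the tertiary 13-OH against Tf2O in step 12 and is removed together with the other silyl ether in step 15.

Step 10
Reactants: 16 silyl ether; 17 phenyl vinyl sulfoxide
Product: 18 methyl 2-{bicyclic core of 16}-4-(phenylsulfinyl)butanoate (C6 and sulfur epimers)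
Conditions: LiN(i-Pr)2 (1.2 equiv), THF, −78 °C; then 17, −78 → −40 °C; AcOH
Reagents that add atoms: none
Why: Michael addition of the ester enolate (the ester α-CH2 is more acidic than the tertiary amide α-CH) to phenyl vinyl sulfoxide, a vinyl cation equivalent, puts C5 and C4 on C6; the C6 center forms unselectively and is corrected in step 17.

Step 11
Reactants: 18 sulfoxide
Product: 19 methyl 2-{6-methylidene-2-(C10 arm)-5-(triethylsilyloxy)bicyclo[3.2.1]octan-1-yl}but-3-enoate (C6 epimers)
Conditions: NaHCO3, toluene, 110 °C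
Reagents that add atoms: none
Why: Thermal syn-elimination of the sulfoxide (Ei) can only take H5 and so gives the terminal alkene C5=C4 without conjugation into the ester.

Step 12
Reactants: 19 amide with α-vinyl ester arm
Product: 22 cyclobutanone (C10–C19(=O)–C4H2–C5 ring cis-fused to ring B on the α face; C6 epimers), via keteniminium triflate 20 (not isolated), via cyclobutaniminium triflate 21 (not isolated)
Conditions: Tf2O (1.2 equiv), 2,4,6-collidine (1.5 equiv), ClCH2CH2Cl, −20 → 80 °C; then H2O, NaHCO3, rt
Reagents that add atoms: water, O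
Why: Tf2O O-sulfonylates the amide and collidine removes H10 to give the keteniminium ion 20, whose electrophilic central carbon C19 is attacked by the terminal alkene carbon C4, after which the developing secondary cation at C5 is captured by the enamine carbon C10 to give the cyclobutaniminium ion 21, which water hydrolyses to the cyclobutanone. The closest known reaction type is the Ghosez intramolecular keteniminium–alkene (2+2) cycloaddition, the more reactive counterpart of the thermal ketene–alkene cycloaddition. The four-membered ring closes by the (2+2) union itself and ring B closes as the fused five-membered ring of a bicyclo[3.2.0]heptane through the three-atom tether C9–C8–C6, not as the bridged bicyclo[3.1.1] alternative. C5 and C10 are necessarily cis on the four-membered ring, and the face is set by C9: on the sp2 carbon C10, which is axial on ring C, the C1 chain turns toward H9 and away from C11, so that C19 ends syn to C11 (α) and C4 is delivered to the α face of ring B, as the target requires. The step needs fused regiochemistry, secured because the terminal alkene places positive charge at the secondary C5 and the tether fits a five-membered ring, and chemoselectivity over the C16 methylene, secured because C15 is anti (trans-diaxial) to C10 in the rigid bicycle and cannot reach the keteniminium carbon. Both C6 epimers should follow the same course because C6 is remote from the controlling C9–C10 axis.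

Step 13
Reactants: 22 cyclobutanone
Product: 23 γ-lactone (C19(=O)–O–C10, C4H2; C6 epimers)
Conditions: H2O2 (30 %), NaOH, MeOH/THF, 0 °C
Reagents that add atoms: hydrogen peroxide, OO
Why: Baeyer–Villiger oxidation, in which the hydroperoxide anion adds to the strained cyclobutanone and the more substituted C10 migrates with retention, inserts oxygen between C19 and C10 and leaves the 16-alkene and the esters untouched.

Step 14
Reactants: 23 γ-lactone
Product: 24 C4-methyl γ-lactone (C4 and C6 epimers)
Conditions: LiN(i-Pr)2 (1.05 equiv), THF, −78 °C; MeI, −78 → −40 °C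
Reagents that add atoms: iodomethane, CI
Why: Kinetic enolization of the γ-lactone (more acidic and more exposed than the hindered C6–H) and SN2 methylation introduce C18, and the C4 configuration is irrelevant because C4 is enolized again in step 17.

Step 15
Reactants: 24 bis-silyl ether
Product: 25 diol (primary C3–OH and tertiary 13-OH)
Conditions: HF·pyridine, pyridine/THF, 0 °C → rt
Reagents that add atoms: none
Why: Fluoride-mediated cleavage of both silyl ethers frees the primary C3 alcohol and the tertiary 13-OH under conditions that spare lactone, ester and the allylic system.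

Step 16
Reactants: 25 diol
Product: 26 C3 aldehyde
Conditions: Dess–Martin periodinane, NaHCO3, CH2Cl2, 0 °C → rt
Reagents that add atoms: none
Why: Dess–Martin oxidation converts the primary alcohol to the C3 aldehyde, and the tertiary 13-OH cannot react.

Step 17
Reactants: 26 aldehyde
Product: 27 15-deoxy target methyl ester as its 3α/3β epimer pair (3,13-dihydroxy 19,10-lactone 7-methyl ester with the 6β ester)
Conditions: KOt-Bu (0.5 equiv), t-BuOH/THF, 0 °C → rt; aq. NH4Cl
Reagents that add atoms: none
Why: Alkoxide-mediated intramolecular aldol addition of the lactone enolate (C4) to the C3 aldehyde closes ring A in a 6-(enolexo)-exo-trig mode, with C4 fixed because the chain on C10 can reach only the exo face of the cis-fused lactone, while C6 equilibrates through its ester enolate to the more stable 6β ester trans to C4 and C3 is left as an epimer pair that step 18 erases.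

Step 18
Reactants: 27 3-epimeric alcohols
Product: 28 3-ketone (13-hydroxy-3-oxo 19,10-lactone 7-methyl ester)
Conditions: Dess–Martin periodinane, NaHCO3, CH2Cl2, rt
Reagents that add atoms: none
Why: Dess–Martin oxidation of the secondary C3 alcohols converges both epimers on the 3-ketone, a β-keto lactone that cannot enolize toward the bridgehead C4.

Step 19
Reactants: 28 3-ketone
Product: 29 3β-alcohol (3β,13-dihydroxy 19,10-lactone 7-methyl ester)
Conditions: KBH(s-Bu)3 (2.5 equiv), THF, −78 °C; aq. NH4Cl
Reagents that add atoms: none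
Why: Reduction with a bulky trialkylborohydride, which avoids the axial β approach blocked by the axial β-hydrogens on C1 and C5 and attacks C3 equatorially, should give the axial 3β-alcohol, and ester and lactone are inert at −78 °C.

Step 20
Reactants: 29 3β-alcohol
Product: 30 15α-alcohol (3β,13,15α-trihydroxy 19,10-lactone 7-methyl ester)
Conditions: SeO2 (0.5 equiv), t-BuOOH (3 equiv), CH2Cl2, rt
Reagents that add atoms: selenium dioxide, O=[Se]=O; tert-butyl hydroperoxide, CC(C)(C)OO
Why: SeO2 allylic hydroxylation (ene reaction at C17 with loss of a C15 hydrogen, then [2,3]-sigmatropic shift) keeps the 16(17)-alkene and delivers oxygen to C15 from the less hindered exo face, syn to C14, to give the 15α-alcohol.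

Step 21
Reactants: 30 15α-alcohol
Product: 31 enone (3β,13-dihydroxy-15-oxo 19,10-lactone 7-methyl ester)
Conditions: MnO2, CH2Cl2, rt
Reagents that add atoms: none
Why: MnO2 oxidizes only the allylic C15 alcohol, giving the 16-en-15-one and leaving the 3β- and 13-hydroxyls alone.

Step 22
Reactants: 31 enone
Product: 32 target methyl ester (3β,13,15β-trihydroxy 19,10-lactone 7-methyl ester)
Conditions: NaBH4, CeCl3·7H2O, MeOH, −78 → −20 °C
Reagents that add atoms: none
Why: Luche 1,2-reduction, in which hydride again approaches C15 from the exo face so that the hydroxyl ends endo (15β, syn to C9 and C11), inverts C15 relative to 30, and CeCl3 suppresses conjugate addition to the methylene ketone.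

Step 23
Reactants: 32 target methyl ester
Product: 33 target gibberellin (3β,13,15β-trihydroxy-20-norgibberell-16-ene-7,19-dioic acid 19,10-lactone)
Conditions: n-PrSLi, HMPA, rt; then dilute HCl to pH 3, 0 °C
Reagents that add atoms: none
Why: SN2 demethylation of the hindered C7 methyl ester by thiolate avoids hydroxide and so spares the lactone and the β-hydroxy lactone (retro-aldol) motif; mild acidification gives the free acid.

**Compound list**

1 | pent-4-enoyl chloride | C=CCCC(=O)Cl | starting material
2 | pyrrolidine | C1CCNC1 | starting material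
3 | 1-(pyrrolidin-1-yl)pent-4-en-1-one | C=CCCC(=O)N1CCCC1 | intermediate
4 | (3-bromopropoxy)(tert-butyl)dimethylsilane | BrCCCO[Si](C)(C)C(C)(C)C | starting material
5 | racemic 2-[3-(tert-butyldimethylsilyloxy)propyl]-1-(pyrrolidin-1-yl)pent-4-en-1-one | C=CCC(CCCO[Si](C)(C)C(C)(C)C)C(=O)N1CCCC1 | intermediate
6 | racemic 6-(tert-butyldimethylsilyloxy)-3-(pyrrolidine-1-carbonyl)hexanal | O=CCC(CCCO[Si](C)(C)C(C)(C)C)C(=O)N1CCCC1 | intermediate
7 | but-3-en-2-one | C=CC(C)=O | starting material
8 | (2S)-6-(tert-butyldimethylsilyloxy)-2-(3-oxobutyl)-3-(pyrrolidine-1-carbonyl)hexanal (both C3 epimers) | O=C[C@@H](CCC(C)=O)C(CCCO[Si](C)(C)C(C)(C)C)C(=O)N1CCCC1 | intermediate (not isolated)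
9 | (4R)-4-[4-(tert-butyldimethylsilyloxy)-1-(pyrrolidine-1-carbonyl)butyl]cyclohex-2-en-1-one | O=C1C=C[C@H](C(CCCO[Si](C)(C)C(C)(C)C)C(=O)N2CCCC2)CC1 | intermediate
10 | 1-(tert-butyldimethylsilyloxy)-1-methoxyethene | C=C(OC)O[Si](C)(C)C(C)(C)C | starting material
11 | methyl 2-{3-(tert-butyldimethylsilyloxy)-6-(C10 arm)cyclohex-2-en-1-yl}acetate, ring substituents trans | CC(C)(C)[Si](C)(C)OC1=C[C@@H](CC(=O)OC)[C@H](C(CCCO[Si](C)(C)C(C)(C)C)C(=O)N2CCCC2)CC1 | intermediate
12 | methyl 2-{(6S)-6-(C10 arm)-3-oxocyclohex-1-en-1-yl}acetate | O=C1C=C(CC(=O)OC)[C@H](C(CCCO[Si](C)(C)C(C)(C)C)C(=O)N2CCCC2)CC1 | intermediate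
13 | (2-bromoallyl)trimethylsilane | C=C(Br)C[Si](C)(C)C | starting material
14 | methyl 2-{1-(2-bromoprop-2-en-1-yl)-2-(C10 arm)-5-oxocyclohexyl}acetate, bromoallyl trans to the C10 arm | C=C(Br)C[C@@]1(CC(=O)CC[C@H]1C(CCCO[Si](C)(C)C(C)(C)C)C(=O)N1CCCC1)CC(=O)OC | intermediate
15 | methyl 2-{5-hydroxy-6-methylidene-2-(C10 arm)bicyclo[3.2.1]octan-1-yl}acetate | C=C1C[C@@]2(C[C@@]1(O)CC[C@H]2C(CCCO[Si](C)(C)C(C)(C)C)C(=O)N1CCCC1)CC(=O)OC | intermediate
16 | methyl 2-{6-methylidene-2-(C10 arm)-5-(triethylsilyloxy)bicyclo[3.2.1]octan-1-yl}acetate | C=C1C[C@@]2(C[C@@]1(O[Si](CC)(CC)CC)CC[C@H]2C(CCCO[Si](C)(C)C(C)(C)C)C(=O)N1CCCC1)CC(=O)OC | intermediate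
17 | phenyl vinyl sulfoxide | C=CS(=O)c1ccccc1 | starting material
18 | methyl 2-{6-methylidene-2-(C10 arm)-5-(triethylsilyloxy)bicyclo[3.2.1]octan-1-yl}-4-(phenylsulfinyl)butanoate (C6 and sulfur epimers) | C=C1C[C@@]2(C[C@@]1(O[Si](CC)(CC)CC)CC[C@H]2C(CCCO[Si](C)(C)C(C)(C)C)C(=O)N1CCCC1)C(CCS(=O)c1ccccc1)C(=O)OC | intermediate
19 | methyl 2-{6-methylidene-2-(C10 arm)-5-(triethylsilyloxy)bicyclo[3.2.1]octan-1-yl}but-3-enoate (C6 epimers) | C=C1C[C@@]2(C[C@@]1(O[Si](CC)(CC)CC)CC[C@H]2C(CCCO[Si](C)(C)C(C)(C)C)C(=O)N1CCCC1)C(C=C)C(=O)OC | intermediate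
20 | keteniminium triflate of 19 (C10=C19=N+ pyrrolidinium) | C=C1C[C@@]2(C[C@@]1(O[Si](CC)(CC)CC)CC[C@H]2C(CCCO[Si](C)(C)C(C)(C)C)=C=[N+]1CCCC1)C(C=C)C(=O)OC.[O-]S(=O)(=O)C(F)(F)F | intermediate (not isolated)
21 | cyclobutaniminium triflate (C19=N+ pyrrolidinium, four-membered ring C10–C19–C4–C5 cis-fused to ring B) | C=C1C[C@]23C[C@@]1(O[Si](CC)(CC)CC)CC[C@H]2[C@@]2(CCCO[Si](C)(C)C(C)(C)C)C(=[N+]1CCCC1)C[C@H]2C3C(=O)OC.[O-]S(=O)(=O)C(F)(F)F | intermediate (not isolated)
22 | cyclobutanone: C/D bicycle fused to ring B, cyclobutanone C10–C19(=O)–C4H2–C5 on the α face, 5β-H, C10 carrying the 3-(tert-butyldimethylsilyloxy)propyl chain (β), 13-OSiEt3, 16-methylene, C7 methyl ester (C6 epimers) | C=C1C[C@]23C[C@@]1(O[Si](CC)(CC)CC)CC[C@H]2[C@@]2(CCCO[Si](C)(C)C(C)(C)C)C(=O)C[C@H]2C3C(=O)OC | intermediate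
23 | 19,10-γ-lactone of the same skeleton with C4H2 (C6 epimers) | C=C1C[C@]23C[C@@]1(O[Si](CC)(CC)CC)CC[C@H]2[C@@]2(CCCO[Si](C)(C)C(C)(C)C)OC(=O)C[C@H]2C3C(=O)OC | intermediate
24 | C4-methyl 19,10-γ-lactone (C4 and C6 epimers) | C=C1C[C@]23C[C@@]1(O[Si](CC)(CC)CC)CC[C@H]2[C@@]2(CCCO[Si](C)(C)C(C)(C)C)OC(=O)C(C)[C@H]2C3C(=O)OC | intermediate
25 | diol: C4-methyl lactone with 3-hydroxypropyl chain on C10 and free 13-OH (C4 and C6 epimers) | C=C1C[C@]23C[C@@]1(O)CC[C@H]2[C@@]2(CCCO)OC(=O)C(C)[C@H]2C3C(=O)OC | intermediate
26 | aldehyde: C4-methyl lactone with 3-oxopropyl chain on C10 and free 13-OH (C4 and C6 epimers) | C=C1C[C@]23C[C@@]1(O)CC[C@H]2[C@@]2(CCC=O)OC(=O)C(C)[C@H]2C3C(=O)OC | intermediate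
27 | 3,13-dihydroxy-20-norgibberell-16-ene-7,19-dioic acid 19,10-lactone 7-methyl ester as its 3α/3β epimer pair (15-deoxy target methyl ester) | C=C1C[C@]23C[C@@]1(O)CC[C@H]2[C@@]12CCC(O)[C@@](C)(C(=O)O1)[C@H]2[C@@H]3C(=O)OC | intermediate
28 | 13-hydroxy-3-oxo-20-norgibberell-16-ene-7,19-dioic acid 19,10-lactone 7-methyl ester | C=C1C[C@]23C[C@@]1(O)CC[C@H]2[C@@]12CCC(=O)[C@@](C)(C(=O)O1)[C@H]2[C@@H]3C(=O)OC | intermediate
29 | 3β,13-dihydroxy-20-norgibberell-16-ene-7,19-dioic acid 19,10-lactone 7-methyl ester | C=C1C[C@]23C[C@@]1(O)CC[C@H]2[C@@]12CC[C@H](O)[C@@](C)(C(=O)O1)[C@H]2[C@@H]3C(=O)OC | intermediate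
30 | 3β,13,15α-trihydroxy-20-norgibberell-16-ene-7,19-dioic acid 19,10-lactone 7-methyl ester (15-epimer of 32) | C=C1[C@H](O)[C@]23C[C@@]1(O)CC[C@H]2[C@@]12CC[C@H](O)[C@@](C)(C(=O)O1)[C@H]2[C@@H]3C(=O)OC | intermediate
31 | 3β,13-dihydroxy-15-oxo-20-norgibberell-16-ene-7,19-dioic acid 19,10-lactone 7-methyl ester | C=C1C(=O)[C@]23C[C@@]1(O)CC[C@H]2[C@@]12CC[C@H](O)[C@@](C)(C(=O)O1)[C@H]2[C@@H]3C(=O)OC | intermediate
32 | 3β,13,15β-trihydroxy-20-norgibberell-16-ene-7,19-dioic acid 19,10-lactone 7-methyl ester (target methyl ester) | C=C1[C@@H](O)[C@]23C[C@@]1(O)CC[C@H]2[C@@]12CC[C@H](O)[C@@](C)(C(=O)O1)[C@H]2[C@@H]3C(=O)OC | intermediate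
33 | target gibberellin: 3β,13,15β-trihydroxy-20-norgibberell-16-ene-7,19-dioic acid 19,10-lactone | C=C1[C@@H](O)[C@]23C[C@@]1(O)CC[C@H]2[C@@]12CC[C@H](O)[C@@](C)(C(=O)O1)[C@H]2[C@@H]3C(=O)O | target

**Step count and risks**

Total step count: 23. Longest linear sequence: 23 steps (compound 1 to compound 33); compounds 2, 4, 7, 10, 13 and 17 are bought.

Steps most likely to fail:

Step 12. The keteniminium carbon may be captured by the silyl ether oxygen of the C1–C3 chain before the alkene adds, or the ring closure may discriminate poorly between the two faces at C10. The fallback sets out from 19 and uses the less electrophilic free ketene. IrCl(CO)(PPh3)2 with (Me2SiH)2O followed by mild aqueous acid should reduce the amide to the aldehyde F1. Pinnick oxidation (NaClO2, NaH2PO4, 2-methylbut-2-ene) should give the carboxylic acid F2, and oxalyl chloride with catalytic DMF the acid chloride F3. Et3N in toluene at 110 °C should then release the ketene F4, which closes by thermal intramolecular ketene–alkene (2+2) cycloaddition and comes back to the route at 22.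

Step 8. The alkenyl–metal intermediate may be protonated (loss of bromine without ring closure) because addition to the hindered, enolizable C13 ketone is slow. The fallback sets out from 12 and closes ring D by radical rather than organometallic addition. TiCl4-promoted conjugate addition of allenyltributylstannane (CH2Cl2, −78 °C) should give the propargyl ketone F5 with the same anti selectivity. SmI2 with HMPA and t-BuOH in THF should then form the C13 ketyl, which cyclizes 5-exo-dig onto the alkyne and comes back to the route at 15.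

Step 17. Equilibration at C6 may stay incomplete, or the aldehyde may degrade under alkoxide during the time that the epimerization needs. The fallback sets out from 24 and separates the two events. C6 is equilibrated first, with no aldehyde present (KOt-Bu cat., t-BuOH/THF, rt), to the 6β ester F6. HF·pyridine should give the diol F7 and Dess–Martin oxidation the aldehyde F8. Ring A is then closed by a brief aldol reaction that no longer has to epimerize C6 (NaOMe cat., MeOH, 0 °C), and the sequence comes back to the route at 27.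

Further compounds
F1 | step 12 | aldehyde: 19 with CHO in place of the pyrrolidine amide (C19 aldehyde on C10) | C=C1C[C@@]2(C[C@@]1(O[Si](CC)(CC)CC)CC[C@H]2C(CCCO[Si](C)(C)C(C)(C)C)C=O)C(C=C)C(=O)OC
F2 | step 12 | carboxylic acid: 19 with CO2H in place of the amide | C=C1C[C@@]2(C[C@@]1(O[Si](CC)(CC)CC)CC[C@H]2C(CCCO[Si](C)(C)C(C)(C)C)C(=O)O)C(C=C)C(=O)OC
F3 | step 12 | acid chloride of F2 | C=C1C[C@@]2(C[C@@]1(O[Si](CC)(CC)CC)CC[C@H]2C(CCCO[Si](C)(C)C(C)(C)C)C(=O)Cl)C(C=C)C(=O)OC
F4 | step 12 | ketene (C10=C19=O) derived from F3 | C=C1C[C@@]2(C[C@@]1(O[Si](CC)(CC)CC)CC[C@H]2C(CCCO[Si](C)(C)C(C)(C)C)=C=O)C(C=C)C(=O)OC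
F5 | step 8 | propargyl ketone: methyl 2-{2-(C10 arm)-5-oxo-1-(prop-2-yn-1-yl)cyclohexyl}acetate, propargyl trans to the C10 arm | C#CC[C@@]1(CC(=O)CC[C@H]1C(CCCO[Si](C)(C)C(C)(C)C)C(=O)N1CCCC1)CC(=O)OC
F6 | step 17 | 6β epimer of 24 (C4 epimers) | C=C1C[C@]23C[C@@]1(O[Si](CC)(CC)CC)CC[C@H]2[C@@]2(CCCO[Si](C)(C)C(C)(C)C)OC(=O)C(C)[C@H]2[C@@H]3C(=O)OC
F7 | step 17 | 6β epimer of diol 25 (C4 epimers) | C=C1C[C@]23C[C@@]1(O)CC[C@H]2[C@@]2(CCCO)OC(=O)C(C)[C@H]2[C@@H]3C(=O)OC
F8 | step 17 | 6β epimer of aldehyde 26 (C4 epimers) | C=C1C[C@]23C[C@@]1(O)CC[C@H]2[C@@]2(CCC=O)OC(=O)C(C)[C@H]2[C@@H]3C(=O)OC
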